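Slowness sets in early here: the south-east flask makes 0.0971 M of Q in its first 2.5 min, yet 0.0193 M between 33 min and 63 min. The south-east flask is charged with less G than E. Each turnover takes one G and one E to one Q, and at the last reading the south-east flask still holds 0.297 M of G unturned, so it has slowed with G in hand.

| flask | G | E | time |
|---|---|---|---|
| south-east | 0.600 M | 1.50 M |  |
| north | 0.600 M | 2.20 M |  |
| west | 0.300 M | 4.50 M | 63 min |

| run | time / min | [Q] / M |
|---|---|---|
| south-east run | 2.5 | 0.0971 |
| south-east run | 4.8 | 0.1474 |
| south-east run | 9.1 | 0.1998 |
| south-east run | 17 | 0.2492 |
| south-east run | 33 | 0.2833 |
| south-east run | 63 | 0.3026 |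
| north run | 2.5 | 0.1117 |
| north run | 4.8 | 0.1624 |
| north run | 9.1 | 0.2165 |
| north run | 17 | 0.2607 |
| north run | 33 | 0.3023 |
| north run | 63 | 0.3211 |

(standard deviation of a reading: 0.002 M)

- Overall: G + E -> Q.
- Constant volume, constant temperature.
- The analysis sees a species whether free or bound.
- "The second partner" is E.
- An order is taken over about fifteen percent of the charge, up and down.

- the exponent of [E] in the starting rate at the charge of the south-east run (at the point where two percent of the G have become Q)
- Q in the west run at 63 min, as a share of the G charged

The south-east flask ends at 1.02 turnovers made per G unturned, a quantity called here the end ratio, and the north flask ends at 1.15. Two extreme flasks can be solved in the head, both taking the ratio at 63 min to follow the E charged and to ignore the G charged. If E has no effect on the ratio, the west flask keeps the north value, a share of 53.5 %. If the ratio grows in step with E, the west flask reaches 2.35, a share of 70.1 %.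

The real flask lies between them, since raising E by a factor 1.47 raised the read ratio by a factor 1.13, an exponent of 0.323. Carried to the west charge, that exponent gives a ratio of 1.45 and so a share of 59.2 %, the reckoning committed to here. The first readings of the two flasks, compared the same way, give an order near 0.366.

The forecast differs from both, with an order of 0.45 (0.25 to 0.7) and a share of 68 % (55 % to 84 %). It holds that “the plateau ratio Q/G-left scales only weakly with E, about √E or less”.

The simulation gives an order of 0.44 and a west share of 61.7 %, which is an end ratio of 1.61, above the south-east 1.02 and the north 1.15 and below the upper extreme 2.35. The north flask had reached a ratio of one at 33.0 min, the south-east flask at 53.6 min.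

    G ⇌ L + J (0.8280 /min, 0.2124 /M/min)
    L + E → Q (0.3804 /M/min)
    E + J ⇌ EJ, settled at all times (2.680 /M)
    2 E → Ju (0.6900 /M/min)

In each flask G opened to L and J, and L took up E to give Q. Meanwhile E went two at a time to Ju, with a first half-life by this step alone of 0.483 min at the south-east charge, shorter than the 4.89 min that flask took to turn a quarter of its G. At the west charge that first half-life is 0.161 min.

(The data are calculated for an exercise, noise included.)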